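Ring A is cut at C6–C1 and C3–C4, which unfolds the hexasubstituted benzoate into two acyclic pieces: an aryl methoxymethyl 1,3-diketone supplying C4–C5–C6 and a keto ester supplying C1–C2–C3, its C3 held as a ketene acetal. The feature exploited is the oxygenation pattern of ring A: C4, which carries the benzophenone carbonyl C7, lies between oxygen-bearing C3 and C5, the signature of a folded poly-β-carbonyl chain. In one operation the diketone dianion adds to the keto ester and acid closes and aromatises the ring, setting all six ring A substituents. The precursor is diketone 6, already carrying ring B with its C2' oxygen benzylated.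

Key step: step 5

Remark: ring A is numbered C1 (CO2Me), C2 (H), C3 (OMe), C4 (bonded to ketone carbon C7), C5 (OH), C6 (OMe) and ring B C1' (bonded to C7), C2' (OH), C4' (Me), C6' (OMe); the structures of 6, 9 and 13 map atom for atom onto the target and need no correction, and the open-chain and cyclic intermediates of step 5 are assumed to form as stereoisomer mixtures, which is irrelevant because aromatisation erases their stereocentres.

Step 1
Reactants: 1 3-methoxy-5-methylphenol
Product: 2 1-(benzyloxy)-3-methoxy-5-methylbenzene
Conditions: BnBr, K2CO3, acetone, reflux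
Reagents that add atoms: benzyl bromide, BrCc1ccccc1
Why: Williamson ether synthesis: the phenoxide formed with K2CO3 should displace bromide from benzyl bromide in an SN2 reaction, and no other nucleophilic site is present.

Step 2
Reactants: 2 1-(benzyloxy)-3-methoxy-5-methylbenzene
Product: 4 1-[2-(benzyloxy)-6-methoxy-4-methylphenyl]ethan-1-one, via aryllithium 3 (not isolated)
Conditions: n-BuLi, THF, 0 °C; then MeC(O)N(OMe)Me, −78 → 0 °C; dilute aqueous HCl
Reagents that add atoms: N-methoxy-N-methylacetamide, CC(=O)N(C)OC
Why: Directed ortho metalation followed by a Weinreb ketone synthesis: C2 of 2 is flanked by two alkoxy groups that jointly coordinate lithium and acidify that position, so aryllithium 3 should form there, and the chelated tetrahedral adduct of the amide survives until work-up, which prevents double addition.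

Step 3
Reactants: 4 1-[2-(benzyloxy)-6-methoxy-4-methylphenyl]ethan-1-one; 5 methyl methoxyacetate
Product: 6 1-[2-(benzyloxy)-6-methoxy-4-methylphenyl]-4-methoxybutane-1,3-dione
Conditions: NaH, THF, 0 °C → reflux; then dilute aqueous HCl
Reagents that add atoms: none
Why: Crossed Claisen condensation: the sodium enolate of methyl ketone 4 should be acylated on carbon by ester 5, the twisted, doubly ortho-substituted aryl ketone resists self-aldol addition, and deprotonation of the 1,3-diketone product drives the equilibrium.

Step 4
Reactants: 7 1,1-dimethoxyethene; 8 methyl chlorooxoacetate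
Product: 9 methyl 4,4-dimethoxy-2-oxobut-3-enoate
Conditions: Et3N (1.1 equiv), Et2O, 0 °C → rt; filtration, distillation under reduced pressure, stored dry
Reagents that add atoms: none
Why: C-acylation of an electron-rich ketene acetal by an acid chloride, an addition–elimination known for trihaloacetyl and oxalyl chlorides: the methylene carbon attacks the acyl chloride to give a dialkoxycarbenium ion from which Et3N removes the vinylic proton, and the push–pull product is too deactivated to be acylated a second time.

Step 5
Reactants: 6 1-[2-(benzyloxy)-6-methoxy-4-methylphenyl]-4-methoxybutane-1,3-dione; 9 methyl 4,4-dimethoxy-2-oxobut-3-enoate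
Product: 13 methyl 4-[2-(benzyloxy)-6-methoxy-4-methylbenzoyl]-3-hydroxy-2,5-dimethoxybenzoate, via dilithio dianion 10 (not isolated), via open-chain aldol adduct 11 (not isolated), via cyclic ketal 12 (not isolated)
Conditions: LiN(iPr)2 (2.1 equiv), THF, −78 → 0 °C; 9, −78 °C; then MsOH (5 equiv), CH2Cl2, −78 → −20 °C, then rt; aqueous NaHCO3
Reagents that add atoms: none
Why: Proposed new method: twofold deprotonation of 6 gives dianion 10, whose more basic terminal methoxy-substituted carbanion (C6) should add 1,2 to the keto carbonyl (C1) of 9, as 1,3-dicarbonyl dianions do with ketones, to give adduct 11 as its dilithium salt; once the keto group has become an alkoxide the ketene acetal is no longer deactivated, so MsOH protonates it at C2 and the dialkoxycarbenium ion at C3 is captured by the diketone enol carbon C4 to give ketal 12, the same bond formation as in the condensation of orthoesters with 1,3-diketones. Ring A thereby closes in a 6-(enolexo)-exo-trig mode, and loss of methanol from C3, elimination of the C1 hydroxyl as water and enolisation of the C5 carbonyl aromatise it irreversibly. The closest known reaction types are (3+3) benzannulations of 1,3-dicarbonyl dianions or their bis-silyl enol ethers with 3-oxo ketene acetals and biomimetic aldol–Claisen cyclisations of polycarbonyl chains, but this pairing of an aryl diketone dianion with an oxalyl-derived ketene acetal is untested. No stereocentre remains in 13, since the two of 11 and the three of 12 are erased on aromatisation. The selectivity needed is attack at the keto carbonyl and not at the ester carbonyl or in conjugate fashion at C3, which lithium chelation by the 1,2-dicarbonyl unit, the hard dilithio nucleophile and −78 °C should secure, together with C- over O-cyclisation, which is secured because O-closure is reversible and only the carbocycle can aromatise. The C2' benzyl ether is kept through the acid so that this oxygen cannot close a chromone onto the diketone, and the ring is closed cold with a non-nucleophilic acid before warming so that the water released on aromatisation meets no remaining ketene acetal and C3 keeps its methyl.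

Step 6
Reactants: 13 methyl 4-[2-(benzyloxy)-6-methoxy-4-methylbenzoyl]-3-hydroxy-2,5-dimethoxybenzoate
Product: 14 pseudocercone A, methyl 3-hydroxy-4-(2-hydroxy-6-methoxy-4-methylbenzoyl)-2,5-dimethoxybenzoate
Conditions: H2 (1 atm), Pd/C, EtOAc, rt
Reagents that add atoms: none
Why: Heterogeneous catalytic hydrogenolysis of an aryl benzyl ether; the diaryl ketone, shielded by four ortho substituents and held in hydrogen bonds, and the methyl ester should not be reduced at 1 atm and room temperature if the reaction is stopped after uptake of one equivalent of H2.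

Compound list
1 | 3-methoxy-5-methylphenol | COc1cc(C)cc(O)c1 | starting material
2 | 1-(benzyloxy)-3-methoxy-5-methylbenzene | COc1cc(C)cc(OCc2ccccc2)c1 | intermediate
3 | [2-(benzyloxy)-6-methoxy-4-methylphenyl]lithium (formed in situ) | [Li]c1c(OC)cc(C)cc1OCc1ccccc1 | intermediate
4 | 1-[2-(benzyloxy)-6-methoxy-4-methylphenyl]ethan-1-one | CC(=O)c1c(OCc2ccccc2)cc(C)cc1OC | intermediate
5 | methyl methoxyacetate | COCC(=O)OC | starting material
6 | 1-[2-(benzyloxy)-6-methoxy-4-methylphenyl]-4-methoxybutane-1,3-dione | COCC(=O)CC(=O)c1c(OCc2ccccc2)cc(C)cc1OC | intermediate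
7 | 1,1-dimethoxyethene | C=C(OC)OC | starting material
8 | methyl chlorooxoacetate | COC(=O)C(Cl)=O | starting material
9 | methyl 4,4-dimethoxy-2-oxobut-3-enoate | COC(=O)C(=O)C=C(OC)OC | intermediate
10 | dilithium 1-[2-(benzyloxy)-6-methoxy-4-methylphenyl]-4-methoxybuta-1,3-diene-1,3-bis(olate), the dianion of 6 (formed in situ) | COC=C(O[Li])C=C(O[Li])c1c(OCc2ccccc2)cc(C)cc1OC | intermediate
11 | methyl 6-[2-(benzyloxy)-6-methoxy-4-methylphenyl]-2-(2,2-dimethoxyethenyl)-2-hydroxy-3-methoxy-4,6-dioxohexanoate, formed as its dilithium salt, stereoisomer mixture (formed in situ) | COC(=O)C(O)(C=C(OC)OC)C(OC)C(=O)CC(=O)c1c(OCc2ccccc2)cc(C)cc1OC | intermediate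
12 | methyl 4-[2-(benzyloxy)-6-methoxy-4-methylbenzoyl]-1-hydroxy-2,5,5-trimethoxy-3-oxocyclohexane-1-carboxylate, stereoisomer mixture (formed in situ) | COC(=O)C1(O)CC(OC)(OC)C(C(=O)c2c(OCc3ccccc3)cc(C)cc2OC)C(=O)C1OC | intermediate
13 | methyl 4-[2-(benzyloxy)-6-methoxy-4-methylbenzoyl]-3-hydroxy-2,5-dimethoxybenzoate | COC(=O)c1cc(OC)c(C(=O)c2c(OCc3ccccc3)cc(C)cc2OC)c(O)c1OC | intermediate
14 | pseudocercone A, methyl 3-hydroxy-4-(2-hydroxy-6-methoxy-4-methylbenzoyl)-2,5-dimethoxybenzoate (no stereocentre) | COC(=O)c1cc(OC)c(C(=O)c2c(O)cc(C)cc2OC)c(O)c1OC | target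

Total step count: 6
Longest linear sequence: 5 steps (steps 1, 2, 3, 5, 6); step 4 is a one-step side branch.

Steps most likely to fail

Step 5. Several things may go wrong:
- The carbanion may attack the ester carbonyl of 9 or add in conjugate fashion, which would lead to an isomeric arene.
- The aldolate may revert.
- The tertiary allylic hydroxyl may ionise before ring closure and leave an open-chain unsaturated diester of the wrong geometry.
- Adventitious water may hydrolyse the ketene acetal, so that C3 ends as a hydroxyl.

The fallback abandons the annulation and joins two intact rings by known chemistry. It sets out from 2 (lithiated to 3 as in step 2) and comes back at 14. Commercial methyl 2-hydroxy-5-methoxybenzoate (COC(=O)c1cc(OC)ccc1O) is brominated ortho to the hydroxyl (Br2, NaOAc, AcOH) to give methyl 3-bromo-2-hydroxy-5-methoxybenzoate F1. O-Methylation (Me2SO4, K2CO3, acetone) gives methyl 3-bromo-2,5-dimethoxybenzoate F2. Miyaura borylation (B2pin2, Pd(dppf)Cl2, KOAc, dioxane, 90 °C) gives methyl 2,5-dimethoxy-3-(4,4,5,5-tetramethyl-1,3,2-dioxaborolan-2-yl)benzoate F3, and oxidation (NaBO3·4H2O, THF/H2O) gives methyl 3-hydroxy-2,5-dimethoxybenzoate F4. Magnesium-mediated ortho-formylation (MgCl2, Et3N, paraformaldehyde, MeCN, reflux), for which C4 is the only free ortho position, should give methyl 4-formyl-3-hydroxy-2,5-dimethoxybenzoate F5. Benzylation (BnBr, K2CO3, DMF) gives methyl 3-(benzyloxy)-4-formyl-2,5-dimethoxybenzoate F6. Aryllithium 3 is added at −78 °C (aldehyde faster than ester; aqueous NH4Cl quench) to give racemic methyl 3-(benzyloxy)-4-{[2-(benzyloxy)-6-methoxy-4-methylphenyl](hydroxy)methyl}-2,5-dimethoxybenzoate F7. Dess–Martin oxidation gives methyl 3-(benzyloxy)-4-[2-(benzyloxy)-6-methoxy-4-methylbenzoyl]-2,5-dimethoxybenzoate F8, and hydrogenolysis of both benzyl ethers (H2, Pd/C, EtOAc) gives 14.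

Step 2. n-BuLi may deprotonate the benzylic CH2 of the ether and set off a Wittig rearrangement, ring metalation may stay incomplete, or the hindered aryllithium may enolise the acetyl donor and not add to it. The fallback removes the benzyl group from the metalation step. It sets out from 1 and comes back at 4. Compound 1 is O-methylated (Me2SO4, K2CO3, acetone) to 1,3-dimethoxy-5-methylbenzene F9, which can only be metalated on the ring between its two oxygens (n-BuLi, THF, 0 °C). Acetylation with N-methoxy-N-methylacetamide gives 1-(2,6-dimethoxy-4-methylphenyl)ethan-1-one F10. BCl3 (CH2Cl2, −78 → 0 °C) cleaves one of the two equivalent ortho methyl ethers through the carbonyl-chelated boron complex and stops there, giving 1-(2-hydroxy-6-methoxy-4-methylphenyl)ethan-1-one F11. Benzylation (BnBr, K2CO3, DMF) gives 4.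

Step 4. The hydrogen chloride formed may destroy the ketene acetal before the amine traps it, the product may be acylated again or oligomerise, and it may hydrolyse on isolation. The fallback builds the acetal carbon by vinylic substitution and not by acylation of a ketene acetal. It sets out from 8 and comes back at 9. Compound 8 acylates 1,1-dichloroethene under AlCl3 (CH2Cl2, 0 °C; Friedel–Crafts-type alkene acylation, loss of HCl on distillation) to give methyl 4,4-dichloro-2-oxobut-3-enoate F12. Both vinylic chlorides are then displaced by NaOMe (2 equiv, MeOH/Et2O, 0 °C) in two addition–elimination steps to give 9; methoxide matches the methyl ester, so transesterification is harmless.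

Further compounds
F1 | step 5 | methyl 3-bromo-2-hydroxy-5-methoxybenzoate | COC(=O)c1cc(OC)cc(Br)c1O
F2 | step 5 | methyl 3-bromo-2,5-dimethoxybenzoate | COC(=O)c1cc(OC)cc(Br)c1OC
F3 | step 5 | methyl 2,5-dimethoxy-3-(4,4,5,5-tetramethyl-1,3,2-dioxaborolan-2-yl)benzoate | COC(=O)c1cc(OC)cc(B2OC(C)(C)C(C)(C)O2)c1OC
F4 | step 5 | methyl 3-hydroxy-2,5-dimethoxybenzoate | COC(=O)c1cc(OC)cc(O)c1OC
F5 | step 5 | methyl 4-formyl-3-hydroxy-2,5-dimethoxybenzoate | COC(=O)c1cc(OC)c(C=O)c(O)c1OC
F6 | step 5 | methyl 3-(benzyloxy)-4-formyl-2,5-dimethoxybenzoate | COC(=O)c1cc(OC)c(C=O)c(OCc2ccccc2)c1OC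
F7 | step 5 | methyl 3-(benzyloxy)-4-{[2-(benzyloxy)-6-methoxy-4-methylphenyl](hydroxy)methyl}-2,5-dimethoxybenzoate (racemic) | COC(=O)c1cc(OC)c(C(O)c2c(OCc3ccccc3)cc(C)cc2OC)c(OCc2ccccc2)c1OC
F8 | step 5 | methyl 3-(benzyloxy)-4-[2-(benzyloxy)-6-methoxy-4-methylbenzoyl]-2,5-dimethoxybenzoate | COC(=O)c1cc(OC)c(C(=O)c2c(OCc3ccccc3)cc(C)cc2OC)c(OCc2ccccc2)c1OC
F9 | step 2 | 1,3-dimethoxy-5-methylbenzene | COc1cc(C)cc(OC)c1
F10 | step 2 | 1-(2,6-dimethoxy-4-methylphenyl)ethan-1-one | CC(=O)c1c(OC)cc(C)cc1OC
F11 | step 2 | 1-(2-hydroxy-6-methoxy-4-methylphenyl)ethan-1-one | CC(=O)c1c(O)cc(C)cc1OC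
F12 | step 4 | methyl 4,4-dichloro-2-oxobut-3-enoate | COC(=O)C(=O)C=C(Cl)Cl
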